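## Retrosynthetic overview
1. Target ⇐ octa-TIPS ether ⇐ Mizoroki–Heck union of a 1-methylidene-trans-2,3-diarylindane with a (2R,3R)-2,3-diaryl-2,3-dihydrobenzofuran-5-yl triflate. This makes the E-alkene, and no ring is formed afterwards.
2. Methylidene indane ⇐ trans-2,3-diarylindan-1-one ⇐ key step: semipinacol 1,2-aryl shift in a cis-1-arylindane-1,2-diol 2-mesylate (aryl moves C1→C2, C1 becomes C=O).
3. Indanediol (the carbocyclic five-membered ring, the only ring formed in this branch) ⇐ Friedel–Crafts opening of an epoxy diaryl carbinol ⇐ (2R,3S)-glycidate + 2 ArLi. Of the two identical aryl groups, one becomes the fused ring and the other migrates.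
4. Dihydrobenzofuran (the only ring formed in the second branch) ⇐ new enantioselective formal [3+2] union of 1,4-benzoquinone with tris-TIPS-resveratrol. The leftover quinone oxygen becomes the triflate handle.
5. All arenes come from resorcinol, 4-iodophenol and benzoquinone. The two-carbon links come from methyl acrylate and vinylmagnesium bromide.

Abbreviations: TIPS = triisopropylsilyl; Ar = 3,5-bis(triisopropylsilyloxy)phenyl; An = 4-(triisopropylsilyloxy)phenyl.

In step 12 the catalyst enantiomer that gives the (2R,3R) series is chosen. The sense must be established by experiment, and both enantiomers are equally available.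

## Route

Step 1
Reactants: 1 resorcinol
Product: 2 1,3-bis(triisopropylsilyloxy)benzene
Conditions: TIPSCl (2.2 equiv), imidazole, DMF, rt
Reagents that add atoms: triisopropylsilyl chloride CC(C)[Si](Cl)(C(C)C)C(C)C
Why: Imidazole-promoted O-silylation of both phenols gives base-stable ethers that leave only C5 sterically open for the next step.

Step 2
Reactants: 2 1,3-bis(triisopropylsilyloxy)benzene
Product: 4 1-iodo-3,5-bis(triisopropylsilyloxy)benzene, via arylboronate 3 (not isolated)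
Conditions: [Ir(OMe)(cod)]2 (1 mol %), 4,4'-di-tert-butyl-2,2'-bipyridine (2 mol %), B2pin2 (0.55 equiv), hexane, 80 °C; evaporate; CuI (10 mol %), 1,10-phenanthroline (20 mol %), KI (1.5 equiv), THF/MeOH/H2O, air, 70 °C
Reagents that add atoms: bis(pinacolato)diboron CC1(C)OB(OC1(C)C)B1OC(C)(C)C(C)(C)O1 (boron in 3 only); potassium iodide [K+].[I-]
Why: Sterically controlled iridium-catalysed aromatic C–H borylation reaches only the carbon meta to both silyloxy groups, and copper-catalysed aerobic iododeboronation exchanges boron for iodine at that same carbon.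

Step 3
Reactants: 5 4-iodophenol
Product: 6 (4-iodophenoxy)triisopropylsilane
Conditions: TIPSCl (1.1 equiv), imidazole, DMF, rt
Reagents that add atoms: triisopropylsilyl chloride CC(C)[Si](Cl)(C(C)C)C(C)C
Why: This is a routine O-silylation of a phenol.

Step 4
Reactants: 6 (4-iodophenoxy)triisopropylsilane; 7 methyl acrylate
Product: 8 methyl (E)-3-An-acrylate
Conditions: Pd(OAc)2 (1 mol %), Et3N, MeCN, 80 °C
Reagents that add atoms: none
Why: The Mizoroki–Heck reaction of an aryl iodide with an acrylate gives the E-cinnamate through syn insertion and syn β-hydride elimination.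

Step 5
Reactants: 8 methyl (E)-3-An-acrylate
Product: 9 methyl (2R,3S)-3-An-oxirane-2-carboxylate (trans)
Conditions: 4,5-di-O-acetyl-1,2-O-isopropylidene-β-L-erythro-hexo-2,3-diulo-2,6-pyranose (25 mol %), Oxone (2KHSO5·KHSO4·K2SO4), NaHCO3, MeCN/aq Na2(EDTA), 0 °C → rt
Reagents that add atoms: potassium peroxymonosulfate [K+].[O-]S(=O)(=O)OO
Why: In this Shi-type asymmetric epoxidation the chiral dioxirane delivers oxygen to one face of the trans-cinnamate through a spiro transition state and sets both epoxide carbons, the L-series ketone being used because the D-series gives the (2S,3R) glycidate.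

Step 6
Reactants: 9 methyl (2R,3S)-3-An-oxirane-2-carboxylate; 4 1-iodo-3,5-bis(triisopropylsilyloxy)benzene
Product: 11 bis(Ar)[(2R,3S)-3-An-oxiran-2-yl]methanol, via aryllithium 10 (not isolated)
Conditions: 4 (2.3 equiv), n-BuLi (2.3 equiv), Et2O, −78 °C; then 9, −78 °C; H2O
Reagents that add atoms: n-butyllithium [Li]CCCC (lithium in 10 only)
Why: Iodine–lithium exchange is followed by double 1,2-addition of the aryllithium to the ester, which at −78 °C is far faster than attack on the epoxide, so both stereocentres are carried through unchanged.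

Step 7
Reactants: 11 bis(Ar)[(2R,3S)-3-An-oxiran-2-yl]methanol
Product: 12 (1S,2R,3S)-1-Ar-3-An-4,6-bis(triisopropylsilyloxy)indane-1,2-diol (1-OH cis to 2-OH; An trans to both)
Conditions: Sc(OTf)3 (10 mol %), CH2Cl2, −40 °C
Reagents that add atoms: none
Why: In this intramolecular Friedel–Crafts alkylation (epoxide–arene cyclisation) scandium chelated by the epoxide oxygen and the tertiary OH opens the benzylic C–O bond, one aryl group attacks through its ortho/para-activated carbon with inversion so that An ends trans to the retained C2–O bond, and keeping the chelate forces the C1–OH cis to the C2–OH.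

Step 8
Reactants: 12 (1S,2R,3S)-1-Ar-3-An-4,6-bis(triisopropylsilyloxy)indane-1,2-diol
Product: 15 (2S,3S)-2-Ar-3-An-4,6-bis(triisopropylsilyloxy)indan-1-one (trans), via mesylate 13 (not isolated), via cis-indanone 14 (not isolated)
Conditions: MsCl, Et3N, CH2Cl2, −10 °C; aqueous wash; KOt-Bu (1.2 equiv), THF, −78 → 0 °C
Reagents that add atoms: methanesulfonyl chloride CS(=O)(=O)Cl (mesyl group in 13 only)
Why: In this semipinacol rearrangement (Tsuchihashi–Suzuki-type 1,2-aryl shift) only the secondary OH is mesylated, the tertiary alkoxide (cis to the mesylate, so it cannot close an epoxide) pushes the anti-periplanar Ar from C1 to C2 with inversion to give the cis ketone, and residual base epimerises the acidic C2 centre to the trans isomer under control of the fixed C3 centre.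

Step 9
Reactants: 15 (2S,3S)-2-Ar-3-An-4,6-bis(triisopropylsilyloxy)indan-1-one
Product: 16 (2S,3S)-2-Ar-3-An-1-methylidene-4,6-bis(triisopropylsilyloxy)indane
Conditions: Cp2TiMe2 (2.5 equiv), toluene, 75 °C, dark
Reagents that add atoms: dimethyltitanocene C[Ti](C)(C1C=CC=C1)C1C=CC=C1
Why: The Petasis methylenation uses a non-basic titanium methylidene, which converts hindered, enolisable ketones into alkenes without touching the C2 and C3 centres.

Step 10
Reactants: 6 (4-iodophenoxy)triisopropylsilane; 17 vinylmagnesium bromide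
Product: 18 triisopropyl(4-vinylphenoxy)silane
Conditions: PdCl2(dppf) (2 mol %), THF, 0 °C → rt
Reagents that add atoms: none
Why: This Kumada–Corriu cross-coupling of an aryl iodide runs under neutral, water-free conditions that the silyl ether tolerates.

Step 11
Reactants: 18 triisopropyl(4-vinylphenoxy)silane; 4 1-iodo-3,5-bis(triisopropylsilyloxy)benzene
Product: 19 (E)-1-An-2-Ar-ethene (tris-TIPS-resveratrol)
Conditions: Pd(OAc)2 (2 mol %), P(o-tol)3 (4 mol %), Et3N, MeCN/toluene, 85 °C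
Reagents that add atoms: none
Why: The Mizoroki–Heck arylation of a styrene at its terminal carbon gives the E-stilbene.

Step 12
Reactants: 19 (E)-1-An-2-Ar-ethene; 20 1,4-benzoquinone
Product: 21 (2R,3R)-2-An-3-Ar-2,3-dihydro-1-benzofuran-5-ol (trans)
Conditions: 20 (1.3 equiv), 3,3-diphenyl-1-(2-methylphenyl)tetrahydro-1H,3H-pyrrolo[1,2-c][1,3,2]oxazaborole·HNTf2 (20 mol %, enantiomer chosen for the configuration of 21), CH2Cl2/MeCN, −78 → −20 °C
Reagents that add atoms: none
Why: Proposed new method: the N-protonated oxazaborolidine binds one quinone carbonyl and shields one face of the adjacent C=C, so the nucleophilic stilbene carbon (the one bearing Ar) adds in Michael fashion through a single alkene face and sets C3, the resulting 4-silyloxybenzyl cation is closed by the neighbouring carbonyl oxygen anti to Ar to set the trans C2 centre, and enolisation gives the phenol; the closest known reaction type is the oxazaborolidinium-catalysed enantioselective formal [3+2] cycloaddition of 2-methoxy-1,4-benzoquinone with 2,3-dihydrofuran (and titanium TADDOLate-promoted quinone–propenylarene couplings), which has not been shown for unsubstituted benzoquinone or for 1,2-diarylethenes.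

Step 13
Reactants: 21 (2R,3R)-2-An-3-Ar-2,3-dihydro-1-benzofuran-5-ol
Product: 22 (2R,3R)-2-An-3-Ar-2,3-dihydro-1-benzofuran-5-yl trifluoromethanesulfonate
Conditions: Tf2O, pyridine, CH2Cl2, 0 °C
Reagents that add atoms: triflic anhydride O=S(=O)(OS(=O)(=O)C(F)(F)F)C(F)(F)F
Why: O-Sulfonylation of the only free phenol turns it into a cross-coupling leaving group without touching the stereocentres.

Step 14
Reactants: 16 (2S,3S)-2-Ar-3-An-1-methylidene-4,6-bis(triisopropylsilyloxy)indane; 22 (2R,3R)-2-An-3-Ar-2,3-dihydro-1-benzofuran-5-yl trifluoromethanesulfonate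
Product: 23 octakis-O-TIPS ether of the target (E-alkene)
Conditions: Pd(OAc)2 (5 mol %), dppp (6 mol %), Et3N, DMF, 80 °C
Reagents that add atoms: none
Why: In this Mizoroki–Heck arylation the aryl group adds to the unhindered CH2 terminus, and syn β-hydride elimination from the freely rotating benzylic CH2 gives the conjugated exocyclic alkene with the aryl group turned away from the peri C7–H (E), as in known arylations of 1-methylidene-2,3-diarylindanes.

Step 15
Reactants: 23 octakis-O-TIPS ether of the target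
Product: 24 CNP0184753.1 (target)
Conditions: Bu4NF (9 equiv), AcOH (9 equiv), THF, 0 °C, under argon
Reagents that add atoms: none
Why: Buffered fluoride desilylation frees all eight phenols under near-neutral conditions that leave the acid-sensitive exocyclic stilbene, the dihydrobenzofuran C–O bond and all four stereocentres untouched.

## Compound list
1 | resorcinol | Oc1cccc(O)c1 | starting material
2 | 1,3-bis(triisopropylsilyloxy)benzene | CC(C)[Si](C(C)C)(C(C)C)Oc1cccc(O[Si](C(C)C)(C(C)C)C(C)C)c1 | intermediate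
3 | 2-Ar-4,4,5,5-tetramethyl-1,3,2-dioxaborolane (not isolated) | CC(C)[Si](C(C)C)(C(C)C)Oc1cc(B2OC(C)(C)C(C)(C)O2)cc(O[Si](C(C)C)(C(C)C)C(C)C)c1 | intermediate
4 | 1-iodo-3,5-bis(triisopropylsilyloxy)benzene | CC(C)[Si](C(C)C)(C(C)C)Oc1cc(I)cc(O[Si](C(C)C)(C(C)C)C(C)C)c1 | intermediate
5 | 4-iodophenol | Oc1ccc(I)cc1 | starting material
6 | (4-iodophenoxy)triisopropylsilane | CC(C)[Si](C(C)C)(C(C)C)Oc1ccc(I)cc1 | intermediate
7 | methyl acrylate | C=CC(=O)OC | starting material
8 | methyl (E)-3-[4-(triisopropylsilyloxy)phenyl]acrylate | COC(=O)/C=C/c1ccc(O[Si](C(C)C)(C(C)C)C(C)C)cc1 | intermediate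
9 | methyl (2R,3S)-3-[4-(triisopropylsilyloxy)phenyl]oxirane-2-carboxylate | COC(=O)[C@@H]1O[C@H]1c1ccc(O[Si](C(C)C)(C(C)C)C(C)C)cc1 | intermediate
10 | 3,5-bis(triisopropylsilyloxy)phenyllithium (not isolated) | [Li]c1cc(O[Si](C(C)C)(C(C)C)C(C)C)cc(O[Si](C(C)C)(C(C)C)C(C)C)c1 | intermediate
11 | bis(Ar)[(2R,3S)-3-An-oxiran-2-yl]methanol | OC(c1cc(O[Si](C(C)C)(C(C)C)C(C)C)cc(O[Si](C(C)C)(C(C)C)C(C)C)c1)(c1cc(O[Si](C(C)C)(C(C)C)C(C)C)cc(O[Si](C(C)C)(C(C)C)C(C)C)c1)[C@@H]1O[C@H]1c1ccc(O[Si](C(C)C)(C(C)C)C(C)C)cc1 | intermediate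
12 | (1S,2R,3S)-1-Ar-3-An-4,6-bis(triisopropylsilyloxy)-2,3-dihydro-1H-indene-1,2-diol | CC(C)[Si](C(C)C)(C(C)C)Oc1ccc([C@H]2c3c(O[Si](C(C)C)(C(C)C)C(C)C)cc(O[Si](C(C)C)(C(C)C)C(C)C)cc3[C@@](O)(c3cc(O[Si](C(C)C)(C(C)C)C(C)C)cc(O[Si](C(C)C)(C(C)C)C(C)C)c3)[C@@H]2O)cc1 | intermediate
13 | (1S,2R,3S)-1-Ar-1-hydroxy-3-An-4,6-bis(triisopropylsilyloxy)-2,3-dihydro-1H-inden-2-yl methanesulfonate (not isolated) | CC(C)[Si](C(C)C)(C(C)C)Oc1ccc([C@H]2c3c(O[Si](C(C)C)(C(C)C)C(C)C)cc(O[Si](C(C)C)(C(C)C)C(C)C)cc3[C@@](O)(c3cc(O[Si](C(C)C)(C(C)C)C(C)C)cc(O[Si](C(C)C)(C(C)C)C(C)C)c3)[C@@H]2OS(C)(=O)=O)cc1 | intermediate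
14 | (2R,3S)-2-Ar-3-An-4,6-bis(triisopropylsilyloxy)indan-1-one, cis (not isolated) | CC(C)[Si](C(C)C)(C(C)C)Oc1ccc([C@H]2c3c(O[Si](C(C)C)(C(C)C)C(C)C)cc(O[Si](C(C)C)(C(C)C)C(C)C)cc3C(=O)[C@H]2c2cc(O[Si](C(C)C)(C(C)C)C(C)C)cc(O[Si](C(C)C)(C(C)C)C(C)C)c2)cc1 | intermediate
15 | (2S,3S)-2-Ar-3-An-4,6-bis(triisopropylsilyloxy)indan-1-one, trans | CC(C)[Si](C(C)C)(C(C)C)Oc1ccc([C@H]2c3c(O[Si](C(C)C)(C(C)C)C(C)C)cc(O[Si](C(C)C)(C(C)C)C(C)C)cc3C(=O)[C@@H]2c2cc(O[Si](C(C)C)(C(C)C)C(C)C)cc(O[Si](C(C)C)(C(C)C)C(C)C)c2)cc1 | intermediate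
16 | (2S,3S)-2-Ar-3-An-1-methylidene-4,6-bis(triisopropylsilyloxy)-2,3-dihydro-1H-indene | CC(C)[Si](C(C)C)(C(C)C)Oc1ccc([C@H]2c3c(O[Si](C(C)C)(C(C)C)C(C)C)cc(O[Si](C(C)C)(C(C)C)C(C)C)cc3C(=C)[C@@H]2c2cc(O[Si](C(C)C)(C(C)C)C(C)C)cc(O[Si](C(C)C)(C(C)C)C(C)C)c2)cc1 | intermediate
17 | vinylmagnesium bromide | C=C[Mg]Br | starting material
18 | triisopropyl(4-vinylphenoxy)silane | C=Cc1ccc(O[Si](C(C)C)(C(C)C)C(C)C)cc1 | intermediate
19 | (E)-3,4',5-tris(triisopropylsilyloxy)stilbene | CC(C)[Si](C(C)C)(C(C)C)Oc1ccc(/C=C/c2cc(O[Si](C(C)C)(C(C)C)C(C)C)cc(O[Si](C(C)C)(C(C)C)C(C)C)c2)cc1 | intermediate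
20 | 1,4-benzoquinone | O=C1C=CC(=O)C=C1 | starting material
21 | (2R,3R)-2-An-3-Ar-2,3-dihydro-1-benzofuran-5-ol | Oc1ccc2c(c1)[C@@H](c1cc(O[Si](C(C)C)(C(C)C)C(C)C)cc(O[Si](C(C)C)(C(C)C)C(C)C)c1)[C@H](c1ccc(O[Si](C(C)C)(C(C)C)C(C)C)cc1)O2 | intermediate
22 | (2R,3R)-2-An-3-Ar-2,3-dihydro-1-benzofuran-5-yl trifluoromethanesulfonate | O=S(=O)(Oc1ccc2c(c1)[C@@H](c1cc(O[Si](C(C)C)(C(C)C)C(C)C)cc(O[Si](C(C)C)(C(C)C)C(C)C)c1)[C@H](c1ccc(O[Si](C(C)C)(C(C)C)C(C)C)cc1)O2)C(F)(F)F | intermediate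
23 | octakis-O-TIPS ether of the target, (E; indane 2S,3S; dihydrobenzofuran 2R,3R) | CC(C)[Si](C(C)C)(C(C)C)Oc1ccc([C@H]2c3c(O[Si](C(C)C)(C(C)C)C(C)C)cc(O[Si](C(C)C)(C(C)C)C(C)C)cc3/C(=C/c3ccc4c(c3)[C@@H](c3cc(O[Si](C(C)C)(C(C)C)C(C)C)cc(O[Si](C(C)C)(C(C)C)C(C)C)c3)[C@H](c3ccc(O[Si](C(C)C)(C(C)C)C(C)C)cc3)O4)[C@@H]2c2cc(O[Si](C(C)C)(C(C)C)C(C)C)cc(O[Si](C(C)C)(C(C)C)C(C)C)c2)cc1 | intermediate
24 | 5-[(2R,3R)-5-{(E)-[(2S,3S)-2-(3,5-dihydroxyphenyl)-4,6-dihydroxy-3-(4-hydroxyphenyl)-2,3-dihydro-1H-inden-1-ylidene]methyl}-2-(4-hydroxyphenyl)-2,3-dihydro-1-benzofuran-3-yl]benzene-1,3-diol (CNP0184753.1) | Oc1ccc([C@H]2c3c(O)cc(O)cc3/C(=C/c3ccc4c(c3)[C@@H](c3cc(O)cc(O)c3)[C@H](c3ccc(O)cc3)O4)[C@@H]2c2cc(O)cc(O)c2)cc1 | target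

## Step count and risks
Total step count: 15. Longest linear sequence: 9 steps (3, 4, 5, 6, 7, 8, 9, 14, 15).

**Step 12 (the proposed new step).**
- Risks: the silylated stilbene may be too weak a nucleophile, the Ar ring may attack the quinone instead of the alkene, and the level and sense of induction are untested.
- The fallback uses known chemistry. It sets out from 19 and 20 and comes back at 21.
- Irradiation of 19 with 20 (450 nm LEDs, benzene, 10 °C) gives, by Paternò–Büchi photoaddition to a quinone carbonyl, the racemic trans spiro-oxetane F1.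
- Catalytic TsOH (CH2Cl2, 0 °C) then triggers the known dienone–phenol 1,2-shift of the benzylic oxetane carbon onto the ring. This expands the oxetane to the dihydrofuran and gives racemic material, that is 21 together with its mirror image F2.
- Compound 21 is obtained pure by preparative chiral-phase SFC.

**Step 8 (semipinacol shift).**
- Risks: the hindered secondary OH may mesylate poorly. The An group at C3 is also anti to the mesylate and could participate. A wrong C1 epimer from step 7 would place Ar syn to the leaving group.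
- The fallback sets out from 12 and comes back at 15, and it needs no leaving group at C2.
- Buffered Dess–Martin oxidation (NaHCO3, CH2Cl2) gives the 1-hydroxyindan-2-one F3.
- Al(Ot-Bu)3 in toluene (60 °C) promotes an α-ketol rearrangement, driven by conjugation of the new aryl ketone. It moves the same Ar group to C2 and gives the 2-hydroxyindan-1-one F4.
- SmI2 (THF/MeOH, −78 °C) removes the tertiary α-hydroxyl, and a trace of DBU equilibrates C2 to trans 15.
- Either C1 epimer of 12 can be used.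

**Step 14 (Heck union).**
- Risks: β-hydride elimination into the ring, or palladium hydride isomerisation of 16 to the indene at 80 °C, and slow insertion next to the C2 aryl group.
- The fallback sets out from 22 and 16 and comes back at 23, with the polarity of the aryl partner reversed.
- Miyaura borylation of 22 (B2pin2, KOAc, PdCl2(dppf), dioxane, 80 °C) gives the pinacol boronate F5.
- F5 is joined to 16 by a base-free oxidative boron-Heck reaction under divalent palladium (Pd(OAc)2, 2,9-dimethyl-1,10-phenanthroline, O2, DMF, 40 °C). This is the manifold already used for arylidene indanes of this family.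

Further compounds
F1 | step 12 | racemic trans-3-Ar-2-An-1-oxaspiro[3.5]nona-5,8-dien-7-one (drawn enantiomer 2R,3S leads to 21) | O=C1C=CC2(C=C1)[C@@H](c1cc(O[Si](C(C)C)(C(C)C)C(C)C)cc(O[Si](C(C)C)(C(C)C)C(C)C)c1)[C@H](c1ccc(O[Si](C(C)C)(C(C)C)C(C)C)cc1)O2
F2 | step 12 | (2S,3S)-2-An-3-Ar-2,3-dihydro-1-benzofuran-5-ol (mirror image of 21) | Oc1ccc2c(c1)[C@H](c1cc(O[Si](C(C)C)(C(C)C)C(C)C)cc(O[Si](C(C)C)(C(C)C)C(C)C)c1)[C@@H](c1ccc(O[Si](C(C)C)(C(C)C)C(C)C)cc1)O2
F3 | step 8 | (1S,3S)-1-Ar-1-hydroxy-3-An-4,6-bis(triisopropylsilyloxy)-1,3-dihydro-2H-inden-2-one | CC(C)[Si](C(C)C)(C(C)C)Oc1ccc([C@H]2c3c(O[Si](C(C)C)(C(C)C)C(C)C)cc(O[Si](C(C)C)(C(C)C)C(C)C)cc3[C@@](O)(c3cc(O[Si](C(C)C)(C(C)C)C(C)C)cc(O[Si](C(C)C)(C(C)C)C(C)C)c3)C2=O)cc1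
F4 | step 8 | (2S,3S)-2-Ar-2-hydroxy-3-An-4,6-bis(triisopropylsilyloxy)indan-1-one | CC(C)[Si](C(C)C)(C(C)C)Oc1ccc([C@H]2c3c(O[Si](C(C)C)(C(C)C)C(C)C)cc(O[Si](C(C)C)(C(C)C)C(C)C)cc3C(=O)[C@@]2(O)c2cc(O[Si](C(C)C)(C(C)C)C(C)C)cc(O[Si](C(C)C)(C(C)C)C(C)C)c2)cc1
F5 | step 14 | 2-[(2R,3R)-2-An-3-Ar-2,3-dihydro-1-benzofuran-5-yl]-4,4,5,5-tetramethyl-1,3,2-dioxaborolane | CC1(C)OB(OC1(C)C)c1ccc2c(c1)[C@@H](c1cc(O[Si](C(C)C)(C(C)C)C(C)C)cc(O[Si](C(C)C)(C(C)C)C(C)C)c1)[C@H](c1ccc(O[Si](C(C)C)(C(C)C)C(C)C)cc1)O2
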